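**Plan**
- Retrosynthesis: the dioxane ring is cut at O-1–C-2 and O-4–C-3 (retro hetero-Diels–Alder) into the o-quinone of a caffeoyl ester and a (Z)-aryl alkene. The C-3 carboxyl is traced back to a dioxolane (glycol cleavage). Further cuts are the caffeoyl C=C (Knoevenagel–Doebner), the ester O–CO (malonate) and ArCH2–CH(OH) (aryl Grignard/Cu + glycidate).
- Enabling feature: the ring atoms O-1/C-8a/C-4a/O-4 are a catechol, i.e. a masked O=C–C=O heterodiene, and C-2/C-3 are the former C=C of a second aryl-C3 unit, as in the presumed biosynthesis of caffeic acid oligomers.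
- Forward order: the lactate arm is made and acylated to a caffeate with a free catechol; a (Z)-styrene is made from D-glyceraldehyde; one oxidative [4+2] closes the only new ring and joins the halves; the C-3 side chain is then cut down to CO2H and the protecting groups are removed.
- Stereochemistry: the lactate centre comes from methyl (R)-glycidate and is never touched. C-2/C-3 become cis from the Z-alkene by suprafacial addition. Their absolute sense comes from the allylic dioxolane stereocentre, which is then excised (its carbon becomes the carboxyl carbon).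

Key step: step 10

Remark: the SMILES defines the cis-(2S,3S)-benzodioxane (H-2/H-3 cis), the less stable diastereomer, so all steps after ring closure avoid base and strong acid. D-glyceraldehyde acetonide is taken as commercial. TBS = tert-butyldimethylsilyl, TIPS = triisopropylsilyl.

**Route**

Step 1
Reactants: 1 4-bromo-2-methoxyphenol
Product: 2 (4-bromo-2-methoxyphenoxy)triisopropylsilane
Conditions: TIPSCl, imidazole, DMF, rt
Reagents that add atoms: chlorotriisopropylsilane (TIPSCl), CC(C)[Si](Cl)(C(C)C)C(C)C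
Why: Standard imidazole-promoted silylation of a phenol; the bulky TIPS ether is chosen because it should tolerate the Grignard, titanate and amine conditions ahead.

Step 2
Reactants: 2 (4-bromo-2-methoxyphenoxy)triisopropylsilane; 3 methyl (2R)-oxirane-2-carboxylate
Product: 5 methyl (2R)-2-hydroxy-3-[3-methoxy-4-(triisopropylsilyloxy)phenyl]propanoate, via arylmagnesium bromide 4 (not isolated)
Conditions: Mg, cat. I2, THF, 50 °C; then CuI (10 mol %), 3, THF, −40 → −20 °C; aq. NH4Cl
Reagents that add atoms: none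
Why: Copper-catalysed SN2 opening of the terminal epoxide by the aryl Grignard reagent occurs at the unsubstituted CH2 faster than addition to the ester at low temperature, so the glycidate stereocentre is untouched and becomes the (R)-lactate centre.

Step 3
Reactants: 5 methyl (2R)-2-hydroxy-3-[3-methoxy-4-(triisopropylsilyloxy)phenyl]propanoate
Product: 6 prop-2-en-1-yl (2R)-2-hydroxy-3-[3-methoxy-4-(triisopropylsilyloxy)phenyl]propanoate
Conditions: allyl alcohol (solvent), Ti(OiPr)4 (0.2 equiv), 80 °C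
Reagents that add atoms: prop-2-en-1-ol, C=CCO
Why: Titanate-mediated transesterification, accelerated by chelation of the α-hydroxy ester and run without base, so the stereocentre is not enolised; the allyl ester can later be cleaved by Pd(0) under neutral conditions.

Step 4
Reactants: 6 prop-2-en-1-yl (2R)-2-hydroxy-3-[3-methoxy-4-(triisopropylsilyloxy)phenyl]propanoate; 7 2,2-dimethyl-1,3-dioxane-4,6-dione (Meldrum's acid)
Product: 8 3-{[(2R)-1-(allyloxy)-3-[3-methoxy-4-(triisopropylsilyloxy)phenyl]-1-oxopropan-2-yl]oxy}-3-oxopropanoic acid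
Conditions: toluene, 100 °C
Reagents that add atoms: none
Why: Thermal alcoholysis of Meldrum's acid (ring opening with loss of acetone) is a standard base-free way to turn a hindered secondary alcohol into its malonic half-ester.

Step 5
Reactants: 8 the malonic half-ester; 9 3,4-dihydroxybenzaldehyde
Product: 10 prop-2-en-1-yl (2R)-2-{[(2E)-3-(3,4-dihydroxyphenyl)prop-2-enoyl]oxy}-3-[3-methoxy-4-(triisopropylsilyloxy)phenyl]propanoate
Conditions: pyridine, piperidine (0.1 equiv), rt → 40 °C
Reagents that add atoms: none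
Why: Knoevenagel–Doebner condensation of the half-ester with the unprotected aldehyde should give the (E)-caffeate by decarboxylative elimination and leaves the catechol free, so no selective deprotection is needed before the key step.

Step 6
Reactants: 11 4-bromobenzene-1,2-diol
Product: 12 4-bromo-1,2-bis(tert-butyldimethylsilyloxy)benzene
Conditions: TBSCl (2.4 equiv), imidazole, DMF, rt
Reagents that add atoms: tert-butylchlorodimethylsilane (TBSCl), CC(C)(C)[Si](C)(C)Cl
Why: Standard silylation of both phenols; the silyl ethers make the later styrene non-phenolic (not oxidised by Ag2O) and only moderately electron-donating.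

Step 7
Reactants: 13 (4R)-2,2-dimethyl-1,3-dioxolane-4-carbaldehyde (D-glyceraldehyde acetonide)
Product: 14 (4S)-4-ethynyl-2,2-dimethyl-1,3-dioxolane
Conditions: dimethyl (1-diazo-2-oxopropyl)phosphonate, K2CO3, MeOH, 0 °C → rt (aldehyde added last)
Reagents that add atoms: dimethyl (1-diazo-2-oxopropyl)phosphonate, COP(=O)(OC)C(=[N+]=[N-])C(C)=O
Why: Ohira–Bestmann (Seyferth–Gilbert) homologation converts the aldehyde into the terminal alkyne with one added carbon and retention at the α-stereocentre (the descriptor becomes S only through the priority change).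

Step 8
Reactants: 12 4-bromo-1,2-bis(tert-butyldimethylsilyloxy)benzene; 14 (4S)-4-ethynyl-2,2-dimethyl-1,3-dioxolane
Product: 15 (4S)-4-{[3,4-bis(tert-butyldimethylsilyloxy)phenyl]ethynyl}-2,2-dimethyl-1,3-dioxolane
Conditions: PdCl2(PhCN)2 (3 mol %), t-Bu3P·HBF4 (6 mol %), CuI (2 mol %), i-Pr2NH, 1,4-dioxane, rt
Reagents that add atoms: none
Why: Sonogashira coupling with a bulky electron-rich phosphine couples electron-rich aryl bromides at room temperature under an amine base that leaves aryl silyl ethers and the acetonide intact.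

Step 9
Reactants: 15 the aryl alkyne
Product: 16 (4S)-4-{(Z)-2-[3,4-bis(tert-butyldimethylsilyloxy)phenyl]ethenyl}-2,2-dimethyl-1,3-dioxolane
Conditions: H2 (1 atm), Lindlar catalyst, quinoline, EtOAc, rt
Reagents that add atoms: none
Why: Lindlar semihydrogenation adds H2 syn to the alkyne and stops at the (Z)-alkene, which secures the geometry that the key step carries into the cis ring.

Step 10
Reactants: 10 the caffeate with free catechol; 16 the (Z)-styrene (3 equiv, excess recoverable)
Product: 18 prop-2-en-1-yl (2R)-2-{[(2E)-3-{(2S,3S)-2-[3,4-bis(tert-butyldimethylsilyloxy)phenyl]-3-[(4R)-2,2-dimethyl-1,3-dioxolan-4-yl]-2,3-dihydro-1,4-benzodioxin-6-yl}prop-2-enoyl]oxy}-3-[3-methoxy-4-(triisopropylsilyloxy)phenyl]propanoate, via o-quinone 17 (not isolated)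
Conditions: Ag2O (3 equiv), 4 Å MS, CH2Cl2–toluene, 0 °C → rt, dark; 10 added slowly to Ag2O/16
Reagents that add atoms: none
Why: Proposed new method: Ag2O dehydrogenates the only free catechol (that of 10) to the o-quinone 17, whose O=C–C=O unit acts as an electron-poor heterodiene towards the electron-rich (Z)-styrene 16 in an inverse-electron-demand hetero-Diels–Alder reaction driven by re-aromatisation; the closest known reaction type is the cycloaddition of o-quinones with propenylbenzenes to 1,4-benzodioxane neolignans (and the Ag2O coupling of caffeates), but a transient caffeate quinone, a Z-alkene and control by an allylic stereocentre have not been combined. The dioxane ring is closed by a suprafacial [4+2] cycloaddition that forms O-4–C-3 and O-1–C-2 in one step (asynchronous, O-4–C-3 ahead). C-2 and C-3 become cis because the Z geometry is carried over, and their absolute configuration (2S,3S) comes from the dioxolane stereocentre: A(1,3) strain in the Z-alkene keeps its C–H eclipsed with the double bond, and the quinone oxygens should approach anti to the allylic C–O bond, as OsO4 does with Z-allylic dioxolanes (ribo-type adduct). Regiochemistry follows from polarisation: the nucleophilic alkene carbon remote from the aryl ring (future C-3) bonds to the quinone oxygen meta to the acrylate, because this releases the phenoxide para to the acrylate, which then closes on the benzylic carbon (C-2). Chemoselectivity is secured because every other phenol is silylated and the remaining alkenes (enoate, allyl ester) are electron-poor or unactivated, and stereospecificity by a non-polar medium and the only moderately donating silyloxy groups, which disfavour a free benzylic cation that could rotate before ring closure.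

Step 11
Reactants: 18 the cycloadduct
Product: 20 prop-2-en-1-yl (2R)-2-{[(2E)-3-{(2S,3S)-2-[3,4-bis(tert-butyldimethylsilyloxy)phenyl]-3-formyl-2,3-dihydro-1,4-benzodioxin-6-yl}prop-2-enoyl]oxy}-3-[3-methoxy-4-(triisopropylsilyloxy)phenyl]propanoate, via diol 19 (not isolated)
Conditions: H5IO6 (2 equiv), EtOAc, rt; crude aldehyde used at once
Reagents that add atoms: none
Why: Periodic acid in ethyl acetate hydrolyses a terminal isopropylidene acetal and cleaves the released 1,2-diol in the same flask (Malaprade glycol cleavage), so the helper stereocentre carbon becomes the formyl carbon on C-3; the α-aryloxy aldehyde is not purified, to avoid enolisation at C-3.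

Step 12
Reactants: 20 the aldehyde
Product: 21 prop-2-en-1-yl (2R)-2-{[(2E)-3-{(2S,3S)-2-[3,4-bis(tert-butyldimethylsilyloxy)phenyl]-3-carboxy-2,3-dihydro-1,4-benzodioxin-6-yl}prop-2-enoyl]oxy}-3-[3-methoxy-4-(triisopropylsilyloxy)phenyl]propanoate
Conditions: NaClO2, NaH2PO4, 2-methyl-2-butene, t-BuOH–H2O, 0 °C → rt
Reagents that add atoms: sodium chlorite, [Na+].[O-]Cl=O
Why: Pinnick oxidation converts the aldehyde into the acid at pH 3–4 without enolising C-3, while 2-methyl-2-butene scavenges HOCl so that the arenes, the enoate and the allyl ester are spared.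

Step 13
Reactants: 21 the mono-acid allyl ester
Product: 22 (2R)-2-{[(2E)-3-{(2S,3S)-2-[3,4-bis(tert-butyldimethylsilyloxy)phenyl]-3-carboxy-2,3-dihydro-1,4-benzodioxin-6-yl}prop-2-enoyl]oxy}-3-[3-methoxy-4-(triisopropylsilyloxy)phenyl]propanoic acid
Conditions: Pd(PPh3)4 (5 mol %), morpholine, THF, rt; pH 3 buffer work-up
Reagents that add atoms: none
Why: Pd(0)-catalysed allyl transfer to morpholine (Tsuji–Trost deallylation) cleaves the allyl ester under near-neutral conditions without touching the enoate ester or C-3, which is present as the non-enolisable carboxylate.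

Step 14
Reactants: 22 the diacid tris-silyl ether
Product: 23 (2R)-2-{[(2E)-3-[(2S,3S)-3-carboxy-2-(3,4-dihydroxyphenyl)-2,3-dihydro-1,4-benzodioxin-6-yl]prop-2-enoyl]oxy}-3-(4-hydroxy-3-methoxyphenyl)propanoic acid (target)
Conditions: HF·pyridine, pyridine, THF, 0 °C → rt; reversed-phase purification (0.1 % HCO2H)
Reagents that add atoms: none
Why: Buffered HF·pyridine cleaves the three aryl silyl ethers through Si–F bond formation under weakly acidic conditions, which avoids phenoxide formation and hence quinone-methide opening or epimerisation of the cis-benzodioxane and ester hydrolysis.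

**Compound list**

1 | 4-bromo-2-methoxyphenol | COc1cc(Br)ccc1O | starting material
2 | (4-bromo-2-methoxyphenoxy)triisopropylsilane | COc1cc(Br)ccc1O[Si](C(C)C)(C(C)C)C(C)C | intermediate
3 | methyl (2R)-oxirane-2-carboxylate | COC(=O)[C@H]1CO1 | starting material
4 | [3-methoxy-4-(triisopropylsilyloxy)phenyl]magnesium bromide | COc1cc([Mg]Br)ccc1O[Si](C(C)C)(C(C)C)C(C)C | intermediate (not isolated)
5 | methyl (2R)-2-hydroxy-3-[3-methoxy-4-(triisopropylsilyloxy)phenyl]propanoate | COC(=O)[C@H](O)Cc1ccc(O[Si](C(C)C)(C(C)C)C(C)C)c(OC)c1 | intermediate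
6 | prop-2-en-1-yl (2R)-2-hydroxy-3-[3-methoxy-4-(triisopropylsilyloxy)phenyl]propanoate | C=CCOC(=O)[C@H](O)Cc1ccc(O[Si](C(C)C)(C(C)C)C(C)C)c(OC)c1 | intermediate
7 | 2,2-dimethyl-1,3-dioxane-4,6-dione (Meldrum's acid) | CC1(C)OC(=O)CC(=O)O1 | starting material
8 | 3-{[(2R)-1-(allyloxy)-3-[3-methoxy-4-(triisopropylsilyloxy)phenyl]-1-oxopropan-2-yl]oxy}-3-oxopropanoic acid | C=CCOC(=O)[C@@H](Cc1ccc(O[Si](C(C)C)(C(C)C)C(C)C)c(OC)c1)OC(=O)CC(=O)O | intermediate
9 | 3,4-dihydroxybenzaldehyde | O=Cc1ccc(O)c(O)c1 | starting material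
10 | prop-2-en-1-yl (2R)-2-{[(2E)-3-(3,4-dihydroxyphenyl)prop-2-enoyl]oxy}-3-[3-methoxy-4-(triisopropylsilyloxy)phenyl]propanoate | C=CCOC(=O)[C@@H](Cc1ccc(O[Si](C(C)C)(C(C)C)C(C)C)c(OC)c1)OC(=O)/C=C/c1ccc(O)c(O)c1 | intermediate
11 | 4-bromobenzene-1,2-diol | Oc1ccc(Br)cc1O | starting material
12 | 4-bromo-1,2-bis(tert-butyldimethylsilyloxy)benzene | CC(C)(C)[Si](C)(C)Oc1ccc(Br)cc1O[Si](C)(C)C(C)(C)C | intermediate
13 | (4R)-2,2-dimethyl-1,3-dioxolane-4-carbaldehyde | O=C[C@H]1COC(C)(C)O1 | starting material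
14 | (4S)-4-ethynyl-2,2-dimethyl-1,3-dioxolane | C#C[C@H]1COC(C)(C)O1 | intermediate
15 | (4S)-4-{[3,4-bis(tert-butyldimethylsilyloxy)phenyl]ethynyl}-2,2-dimethyl-1,3-dioxolane | CC(C)(C)[Si](C)(C)Oc1ccc(C#C[C@H]2COC(C)(C)O2)cc1O[Si](C)(C)C(C)(C)C | intermediate
16 | (4S)-4-{(Z)-2-[3,4-bis(tert-butyldimethylsilyloxy)phenyl]ethenyl}-2,2-dimethyl-1,3-dioxolane | CC(C)(C)[Si](C)(C)Oc1ccc(/C=C\[C@H]2COC(C)(C)O2)cc1O[Si](C)(C)C(C)(C)C | intermediate
17 | prop-2-en-1-yl (2R)-2-{[(2E)-3-(3,4-dioxocyclohexa-1,5-dien-1-yl)prop-2-enoyl]oxy}-3-[3-methoxy-4-(triisopropylsilyloxy)phenyl]propanoate (o-quinone) | C=CCOC(=O)[C@@H](Cc1ccc(O[Si](C(C)C)(C(C)C)C(C)C)c(OC)c1)OC(=O)/C=C/C1=CC(=O)C(=O)C=C1 | intermediate (not isolated)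
18 | prop-2-en-1-yl (2R)-2-{[(2E)-3-{(2S,3S)-2-[3,4-bis(TBSO)phenyl]-3-[(4R)-2,2-dimethyl-1,3-dioxolan-4-yl]-2,3-dihydro-1,4-benzodioxin-6-yl}prop-2-enoyl]oxy}-3-[3-methoxy-4-(TIPSO)phenyl]propanoate | C=CCOC(=O)[C@@H](Cc1ccc(O[Si](C(C)C)(C(C)C)C(C)C)c(OC)c1)OC(=O)/C=C/c1ccc2c(c1)O[C@H]([C@H]1COC(C)(C)O1)[C@H](c1ccc(O[Si](C)(C)C(C)(C)C)c(O[Si](C)(C)C(C)(C)C)c1)O2 | intermediate
19 | prop-2-en-1-yl (2R)-2-{[(2E)-3-{(2S,3R)-2-[3,4-bis(TBSO)phenyl]-3-[(1R)-1,2-dihydroxyethyl]-2,3-dihydro-1,4-benzodioxin-6-yl}prop-2-enoyl]oxy}-3-[3-methoxy-4-(TIPSO)phenyl]propanoate (same geometry as 18; descriptor changes by priority) | C=CCOC(=O)[C@@H](Cc1ccc(O[Si](C(C)C)(C(C)C)C(C)C)c(OC)c1)OC(=O)/C=C/c1ccc2c(c1)O[C@H]([C@H](O)CO)[C@H](c1ccc(O[Si](C)(C)C(C)(C)C)c(O[Si](C)(C)C(C)(C)C)c1)O2 | intermediate (not isolated)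
20 | prop-2-en-1-yl (2R)-2-{[(2E)-3-{(2S,3S)-2-[3,4-bis(TBSO)phenyl]-3-formyl-2,3-dihydro-1,4-benzodioxin-6-yl}prop-2-enoyl]oxy}-3-[3-methoxy-4-(TIPSO)phenyl]propanoate | C=CCOC(=O)[C@@H](Cc1ccc(O[Si](C(C)C)(C(C)C)C(C)C)c(OC)c1)OC(=O)/C=C/c1ccc2c(c1)O[C@H](C=O)[C@H](c1ccc(O[Si](C)(C)C(C)(C)C)c(O[Si](C)(C)C(C)(C)C)c1)O2 | intermediate
21 | prop-2-en-1-yl (2R)-2-{[(2E)-3-{(2S,3S)-2-[3,4-bis(TBSO)phenyl]-3-carboxy-2,3-dihydro-1,4-benzodioxin-6-yl}prop-2-enoyl]oxy}-3-[3-methoxy-4-(TIPSO)phenyl]propanoate | C=CCOC(=O)[C@@H](Cc1ccc(O[Si](C(C)C)(C(C)C)C(C)C)c(OC)c1)OC(=O)/C=C/c1ccc2c(c1)O[C@H](C(=O)O)[C@H](c1ccc(O[Si](C)(C)C(C)(C)C)c(O[Si](C)(C)C(C)(C)C)c1)O2 | intermediate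
22 | (2R)-2-{[(2E)-3-{(2S,3S)-2-[3,4-bis(TBSO)phenyl]-3-carboxy-2,3-dihydro-1,4-benzodioxin-6-yl}prop-2-enoyl]oxy}-3-[3-methoxy-4-(TIPSO)phenyl]propanoic acid | OC(=O)[C@@H](Cc1ccc(O[Si](C(C)C)(C(C)C)C(C)C)c(OC)c1)OC(=O)/C=C/c1ccc2c(c1)O[C@H](C(=O)O)[C@H](c1ccc(O[Si](C)(C)C(C)(C)C)c(O[Si](C)(C)C(C)(C)C)c1)O2 | intermediate
23 | (2R)-2-{[(2E)-3-[(2S,3S)-3-carboxy-2-(3,4-dihydroxyphenyl)-2,3-dihydro-1,4-benzodioxin-6-yl]prop-2-enoyl]oxy}-3-(4-hydroxy-3-methoxyphenyl)propanoic acid | COc1cc(C[C@@H](OC(=O)/C=C/c2ccc3c(c2)O[C@H](C(=O)O)[C@H](c2ccc(O)c(O)c2)O3)C(=O)O)ccc1O | target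

**Step count and risks**

Total: 14 steps. Longest linear sequence: 10 steps (steps 1–5 and 10–14).

Steps most likely to fail:

1. Step 10 (labelled). Possible failures are addition of unoxidised catechol to the transient quinone (oligomers), cycloaddition through the carbon diene of the quinone, a stepwise zwitterionic closure with rotation about C-2–C-3 (trans ring), attack on the other alkene face (2R,3R ring) or reversed regiochemistry. If only the face is wrong, the helper from (S)-glyceraldehyde acetonide would serve. The fallback uses known chemistry, sets out from 16 and returns at 18. Thiyl-radical isomerisation (PhSSPh cat., hν) should give the (E)-alkene (4S)-4-{(E)-2-[3,4-bis(TBSO)phenyl]ethenyl}-2,2-dimethyl-1,3-dioxolane F1. Shi epoxidation (D-fructose-derived ketone, Oxone, buffered MeCN–dimethoxymethane–H2O, 0 °C; reagent-controlled, face chosen by analogy with trans-β-methylstyrene) should give the trans-epoxide F2. Its benzylic carbon is opened with inversion by the phenoxide of 3-bromo-4-hydroxybenzaldehyde (K2CO3, DMF, 40 °C) to the bromoaryl ether alcohol F3. Pd-catalysed intramolecular C–O coupling of the secondary alcohol (Pd(OAc)2, t-BuXPhos, K3PO4, toluene, 80 °C; retention) closes the cis-benzodioxane carbaldehyde F4. Knoevenagel–Doebner condensation of F4 with half-ester 8 (pyridine, cat. piperidine) gives 18. One inversion (benzylic C) and one retention from an E-alkene give the same cis-(2S,3S) ring, with regiochemistry fixed by the positions of OH and Br on the arene.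

2. Step 7. Possible failures are enolisation of the α-alkoxy aldehyde under K2CO3/MeOH before homologation (erosion of the helper stereocentre) and loss of the volatile alkyne on isolation. The fallback sets out from 13 and returns at 15. Corey–Fuchs dibromo-olefination (CBr4, PPh3, CH2Cl2, 0 °C; no base) gives (4S)-4-(2,2-dibromoethenyl)-2,2-dimethyl-1,3-dioxolane F5. n-BuLi (2 equiv, THF, −78 °C) converts it into the lithium acetylide F6. ZnCl2 gives the alkynylzinc chloride F7, which is coupled in the same flask with 12 (Negishi coupling, Pd(PPh3)4, THF, 50 °C) to 15, so the free alkyne 14 and step 8 are bypassed.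

3. Step 5. Possible failures are slow condensation of the hindered half-ester, so that simple decarboxylation to the acetate ester, aminolysis of the allyl ester by piperidine and air oxidation of the catechol product compete. The fallback sets out from 6 and returns at 10. Alcohol 6 is acylated (EDC·HCl, DMAP, CH2Cl2) with (2E)-3-(3,4-diacetoxyphenyl)prop-2-enoic acid F8 (from commercial caffeic acid, Ac2O, pyridine) to the diacetate ester F9. The two aryl acetates are then cleaved chemoselectively with hydrazinium acetate (DMF, rt) to 10, so steps 4 and 5 are bypassed.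

**Further compounds**

F1 | step 10 | (4S)-4-{(E)-2-[3,4-bis(tert-butyldimethylsilyloxy)phenyl]ethenyl}-2,2-dimethyl-1,3-dioxolane | CC(C)(C)[Si](C)(C)Oc1ccc(/C=C/[C@H]2COC(C)(C)O2)cc1O[Si](C)(C)C(C)(C)C
F2 | step 10 | (4R)-4-{(2S,3R)-3-[3,4-bis(tert-butyldimethylsilyloxy)phenyl]oxiran-2-yl}-2,2-dimethyl-1,3-dioxolane | CC(C)(C)[Si](C)(C)Oc1ccc([C@H]2O[C@@H]2[C@H]2COC(C)(C)O2)cc1O[Si](C)(C)C(C)(C)C
F3 | step 10 | 3-bromo-4-{(1S,2S)-1-[3,4-bis(tert-butyldimethylsilyloxy)phenyl]-2-[(4R)-2,2-dimethyl-1,3-dioxolan-4-yl]-2-hydroxyethoxy}benzaldehyde | O=Cc1ccc(O[C@@H](c2ccc(O[Si](C)(C)C(C)(C)C)c(O[Si](C)(C)C(C)(C)C)c2)[C@H](O)[C@H]2COC(C)(C)O2)c(Br)c1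
F4 | step 10 | (2S,3S)-2-[3,4-bis(tert-butyldimethylsilyloxy)phenyl]-3-[(4R)-2,2-dimethyl-1,3-dioxolan-4-yl]-2,3-dihydro-1,4-benzodioxine-6-carbaldehyde | O=Cc1ccc2c(c1)O[C@H]([C@H]1COC(C)(C)O1)[C@H](c1ccc(O[Si](C)(C)C(C)(C)C)c(O[Si](C)(C)C(C)(C)C)c1)O2
F5 | step 7 | (4S)-4-(2,2-dibromoethenyl)-2,2-dimethyl-1,3-dioxolane | BrC(Br)=C[C@H]1COC(C)(C)O1
F6 | step 7 | lithium {[(4S)-2,2-dimethyl-1,3-dioxolan-4-yl]ethynide} | [Li]C#C[C@H]1COC(C)(C)O1
F7 | step 7 | chloro{[(4S)-2,2-dimethyl-1,3-dioxolan-4-yl]ethynyl}zinc | Cl[Zn]C#C[C@H]1COC(C)(C)O1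
F8 | step 5 | (2E)-3-(3,4-diacetoxyphenyl)prop-2-enoic acid | CC(=O)Oc1ccc(/C=C/C(=O)O)cc1OC(C)=O
F9 | step 5 | prop-2-en-1-yl (2R)-2-{[(2E)-3-(3,4-diacetoxyphenyl)prop-2-enoyl]oxy}-3-[3-methoxy-4-(triisopropylsilyloxy)phenyl]propanoate | C=CCOC(=O)[C@@H](Cc1ccc(O[Si](C(C)C)(C(C)C)C(C)C)c(OC)c1)OC(=O)/C=C/c1ccc(OC(C)=O)c(OC(C)=O)c1
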